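# Proposed synthesis of 4-[(S)-hydroxy{(3R,4R)-4-[(R)-hydroxy(4-hydroxy-3-methoxyphenyl)methyl]oxolan-3-yl}methyl]-2-methoxyphenol (18)

Atom labels used throughout: the ring is O1, C2, C3, C4, C5; Ca is the carbinol carbon on C3 and Cb the carbinol carbon on C4. These labels are kept for all intermediates, also where a systematic name numbers the ring the other way round.

## The problem

1. Compound 18 is an oxolane that carries one 4-hydroxy-3-methoxyphenyl carbinol on each of two neighbouring ring carbons, Ca on C3 and Cb on C4, with the two side chains trans.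
2. The two halves have the same constitution, but the four contiguous stereocentres are Ca (S), C3 (R), C4 (R) and Cb (R). The ring pair is like and the carbinol pair unlike, so the molecule has neither a C2 axis nor a mirror plane, and no dimerisation can deliver all four centres at once.
3. Each carbinol therefore has to be set against its own ring carbon in a separate event. C4 can control Cb if both arise in one stereospecific addition, C4 can control C3 thermodynamically while C3 carries an enolisable acyl group, and Ca, the centre that breaks the symmetry, is best left to a reagent.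
4. The fragile parts are the two p-oxygenated benzylic alcohols, which ionise under acid (epimerisation, ether formation, elimination) and can be lost on hydrogenolysis, and the phenols, which must stay masked until the end.
5. C2 and C5 are plain CH2 groups, so any route through lactones must later remove carbonyl groups next to benzylic C–O bonds.
6. The enabling feature is that Cb and C4 are adjacent centres directly beside the ring bond C3–C4, and that C4 is joined to C3 a second time through C5–O1–C2. Cutting C3–C4 and Cb–O uncovers an (E)-cinnamyl propargyl ether, a 1,6-enyne in which the alkene C4=Cb can add to the alkyne carbon C3 while a hydroxyl group is delivered to Cb.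
7. The exocyclic methylene that such a cyclisation leaves on C3 is a one-carbon handle that becomes Ca.

## Retrosynthesis

**Protecting groups (18 ⇐ 17 ⇐ 16).** The two aryl O–benzyl bonds and the Cb O–Si bond are cut last. Benzyl ethers on the phenols survive hydride, Grignard, borane, base and cationic gold; a silyl ether on Cb–OH is needed so that this hydroxyl cannot lactolise onto the C3 formyl group or quench organometallics. Removing silicon first (16 to 17) leaves a neutral hydrogenolysis as the final step, so the free phenols never meet base. The forward steps must spare the two ionisable benzylic C–OH bonds.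

**Ca (16 ⇐ 15 ⇐ 14 ⇐ 11 + 13, 13 from 12).** The Ca–H bond is cut back to aryl ketone 15, and the Ca–aryl bond back to aldehyde 11 and aryl Grignard reagent 13, made from commercial bromide 12. Direct addition of 13 to 11 is not trusted for Ca: a Felkin–Anh analysis with the C4 branch as the large group predicts the wrong (R) epimer. The same analysis predicts the wanted (S) epimer for hydride addition to ketone 15, so a CBS reduction there should be a matched case of catalyst and substrate control. The cost is one oxidation (14 to 15). The gain is that the symmetry-breaking centre is set by a reagent, independently of Cb.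

**C3 and the formyl group (11 ⇐ 10 ⇐ 9 ⇐ 8 ⇐ 7 ⇐ 6).** The formyl carbon of 11 is traced to the exocyclic methylene of 7, the silyl ether of 6, through hydroboration (borane 8), oxidation to alcohol 9 and oxidation to aldehyde 10. Hydroboration should add hydrogen to C3 from the face away from the C4 side chain and so give the cis series. This is accepted, because the α-centre of aldehyde 10 can be equilibrated to the more stable trans aldehyde 11. The alternative of forming the Ca–C3 bond directly from the alkene would add a carbon or lose control of C3. The sequence asks for a regioselective anti-Markovnikov hydroboration and a clean base-mediated epimerisation.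

**Key disconnection (6 ⇐ 5).** The ring bond C3–C4 and the Cb–O bond are cut together. Alcohol 6, with one ring and two stereocentres, goes back to the achiral, acyclic enyne 5 and a hydroxyl group from the aqueous medium. Cutting C4–Cb instead (aldol or allylation logic) would need a preformed chiral ring nucleophile; cutting a ring C–O bond would leave both centres to be set elsewhere. The forward reaction must close the ring 5-exo, choose one face of the alkene, and add carbon and oxygen anti across the E double bond.

**Enyne (5 ⇐ 3 + 4; 3 ⇐ 2 ⇐ 1).** The propargylic O–CH2 bond is cut by Williamson logic to cinnamyl alcohol 3 and propargyl bromide 4. Alcohol 3 comes from benzyl ester 2 by 1,2-reduction, and 2 from ferulic acid 1 by double O-benzylation. The E geometry, which later decides the Cb/C4 relationship, is bought with 1 and never touched.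

## Roads not taken

**Alternative 1: double dynamic-kinetic reduction of a dimeric aroylsuccinate.**
- Cut: the C3–C4 bond (oxidative α,α'-coupling, giving dimethyl 2,3-bis[4-(benzyloxy)-3-methoxybenzoyl]butanedioate A1) and both carbinol C–H bonds.
- Forward key step: RuCl(p-cymene)(TsDPEN) with HCO2H/Et3N would reduce both aryl ketones of A1 while the acidic C3 and C4 centres equilibrate. Each γ-hydroxy ester would then lactonise to the C2-symmetric, cis-fused bis-lactone A2 with both aryl groups exo.
- Merits: four stereocentres in one catalytic operation from a substrate two steps from commodity chemicals, with reagent control throughout. The cis ring fusion of A2 translates into the trans C3/C4 relation of the later oxolane without any epimerisation.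
- Weak points for this target: A2 has like-configured carbinol carbons, whereas 18 needs them unlike. After the lactones are reduced, one of two homotopic benzylic alcohols would have to be inverted. That means a statistical monofunctionalisation followed by substitution at an electron-rich benzylic centre that prefers to ionise. Both lactone carbonyls must also be reduced, and the oxolane closed between two primary carbons in the presence of the benzylic alcohols.
- Comparison: this road is clearly better in stereocentres per step and does not depend on an uncertain ligand–substrate fit. The chosen plan has to set against it that it never passes through a symmetric intermediate, so the unlike carbinol pair comes from two independent events (hydroxyl capture at Cb, ketone reduction at Ca), and that the ring ether is in place from the cyclisation onward.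

**Alternative 2: singlet-oxygen cycloaddition to a ring-locked diene.**
- Cut: both carbinol C–O bonds at once.
- Forward key step: photosensitised singlet oxygen would add [4+2] to the s-cis-locked diene A3, (3Z,4Z)-3,4-bis{[4-(benzyloxy)-3-methoxyphenyl]methylidene}oxolane with the aryl groups pointing outward. The product is the meso endoperoxide A4, a cis-3,6-diaryl-3,6-dihydro-1,2-dioxine fused to a 2,5-dihydrofuran.
- Merits: Ca–O and Cb–O are formed in one step in the unlike relation that 18 actually has, no oxygen protecting group is needed, and the sequence is short.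
- Weak points: A4 is achiral. All absolute information and the trans C3/C4 relation would have to be introduced afterwards, on a tetrasubstituted ring alkene flanked by two carbinols that are both benzylic and allylic. Catalytic hydrogenation adds syn and would give the cis ring; an enantioselective net trans reduction that desymmetrises the meso system has no reliable precedent. Hydrogenolysis of the doubly activated C–O bonds would compete, and the peroxide is prone to base-induced Kornblum–DeLaMare rearrangement.
- Comparison: this road is as good or better for the Ca/Cb relation and for step count up to the oxygenated skeleton. The chosen plan has to set against it that its ring-forming step fixes the absolute configuration of two centres, and that the trans ring relation is reached by a simple equilibration.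

**Alternative 3: asymmetric Baeyer–Villiger expansion of a cyclobutanone.**
- Cut: the O1–C2 bond, by oxygen insertion.
- Forward key step: Sc(OTf)3, a chiral N,N'-dioxide ligand and H2O2 would convert cyclobutanone A5, which already carries the silylated Ca carbinol, into γ-lactone A6 with Ca and C3 as in the target.
- Merits: a mild catalytic ring expansion sets C3. The lactone enolate then reacts trans to the C3 substituent, so an aldol with aldehyde A7 would give the trans C3/C4 relation directly, where the chosen plan needs an epimerisation.
- Weak points: A5 needs its Ca centre from a separate asymmetric step. That centre lies outside the ring and gives little bias between the two α-methylene groups, so migration selectivity rests on the catalyst alone, with a 3-alkyl cyclobutanone. Cb would arise in an aldol whose carbinol selectivity is usually modest, so a further oxidation–reduction pair is likely. The lactone carbonyl must finally be reduced to CH2, by diol formation and selective cyclisation or by Lewis-acid/silane reduction, which would ionise the benzylic C–O bonds.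
- Comparison: this road is equal or better at the ring junction and uses a robust enolate reaction. The chosen plan has to set against it that Cb and C4 arise together by a stereospecific addition, and that no carbonyl group has to be removed from the ring.

Key step: step 4

## Remarks on the chemistry (assumptions)

- Which hand of the ligand favours the (R,R) enantiomer 6 is not assigned in advance. The first run shows the sense of induction and settles the choice of complex.
- The hydroboration in step 6 is expected to give mainly the 3,4-cis alcohol. Any trans epimer is carried along and converges in step 7.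

## Steps

Step 1
Reactants: 1 ferulic acid
Product: 2 benzyl (E)-3-[4-(benzyloxy)-3-methoxyphenyl]prop-2-enoate
Conditions: BnBr (2.4 equiv), K2CO3, DMF, 60 °C
Reagents that add atoms: benzyl bromide, BrCc1ccccc1
Why: Williamson O-alkylation of the phenoxide and SN2 esterification of the carboxylate by the same reagent; the E alkene is not touched.

Step 2
Reactants: 2 benzyl (E)-3-[4-(benzyloxy)-3-methoxyphenyl]prop-2-enoate
Product: 3 (E)-3-[4-(benzyloxy)-3-methoxyphenyl]prop-2-en-1-ol
Conditions: i-Bu2AlH (2.5 equiv), CH2Cl2, −78 → 0 °C; aq. potassium sodium tartrate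
Reagents that add atoms: none
Why: 1,2-Reduction of a cinnamate ester by i-Bu2AlH gives the allylic alcohol without conjugate reduction; the aryl benzyl ether is inert and the released benzyl alcohol is removed on purification.

Step 3
Reactants: 3 (E)-3-[4-(benzyloxy)-3-methoxyphenyl]prop-2-en-1-ol; 4 propargyl bromide
Product: 5 1-(benzyloxy)-2-methoxy-4-[(E)-3-(prop-2-yn-1-yloxy)prop-1-en-1-yl]benzene
Conditions: NaH, THF, 0 °C; then 4, n-Bu4NI (cat.), 0 °C → rt
Reagents that add atoms: none
Why: Williamson ether synthesis; the sodium alkoxide displaces bromide at the unhindered propargylic carbon and the alkene geometry is retained.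

Step 4
Reactants: 5 1-(benzyloxy)-2-methoxy-4-[(E)-3-(prop-2-yn-1-yloxy)prop-1-en-1-yl]benzene
Product: 6 (R)-[4-(benzyloxy)-3-methoxyphenyl][(3R)-4-methylideneoxolan-3-yl]methanol
Conditions: DTBM-SEGPHOS(AuCl)2 (3 mol %, enantiomer chosen for the (R,R) product), AgOTf (6 mol %), 1,4-dioxane/H2O 6:1, rt
Reagents that add atoms: water, O
Why: Chloride abstraction by AgOTf gives a cationic monovalent gold centre that binds the terminal alkyne; the alkene carbon C4 then attacks the internal alkyne carbon C3 in a 5-exo-dig closure of the oxolane, giving a cyclopropyl gold carbene whose positive charge is shared by the benzylic carbon Cb and stabilised by the p-benzyloxyaryl group. Water opens this species at Cb on the face opposite the new C3–C4 bond, and protodeauration of the alkenylgold leaves the exocyclic methylene on C3. The closest known reaction type is the gold- or platinum-catalysed hydroxy- and alkoxycyclisation of 1,6-enynes, which is anti-stereospecific and has been rendered enantioselective with chiral bisphosphine digold chlorides. C4 is set by the catalyst alone, through its choice between the two faces of the alkene of the achiral substrate. Cb is set relative to C4 by the anti addition across the E double bond, which by geometry gives the like (R,R) pair and would give the unlike pair from a Z alkene. The step needs 5-exo over 6-endo closure and capture by water over skeletal rearrangement: the aryl group places the cationic character at Cb and so fixes both ring size and site of attack, and water as co-solvent should outrun rearrangement. A terminal alkyne is used because it carries no arene that could close a second ring by formal [4+2] cycloaddition.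

Step 5
Reactants: 6 (R)-[4-(benzyloxy)-3-methoxyphenyl][(3R)-4-methylideneoxolan-3-yl]methanol
Product: 7 tert-butyl{(R)-[4-(benzyloxy)-3-methoxyphenyl][(3R)-4-methylideneoxolan-3-yl]methoxy}dimethylsilane
Conditions: TBSOTf, 2,6-lutidine, CH2Cl2, −78 → 0 °C
Reagents that add atoms: tert-butyldimethylsilyl trifluoromethanesulfonate, CC(C)(C)[Si](C)(C)OS(=O)(=O)C(F)(F)F
Why: Silylation of a hindered secondary alcohol with a silyl triflate and a hindered base; the buffered, cold medium should not ionise the benzylic C–O bond, and the ether keeps Cb–OH from forming a lactol with the later C3 formyl group.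

Step 6
Reactants: 7 tert-butyl{(R)-[4-(benzyloxy)-3-methoxyphenyl][(3R)-4-methylideneoxolan-3-yl]methoxy}dimethylsilane
Product: 9 [(3R,4R)-4-{(R)-[4-(benzyloxy)-3-methoxyphenyl][(tert-butyldimethylsilyl)oxy]methyl}oxolan-3-yl]methanol (3,4-cis), via 9-alkyl-9-borabicyclo[3.3.1]nonane 8 (not isolated)
Conditions: 9-BBN, THF, 0 °C → rt; then aq. NaOH, H2O2, 0 °C → rt
Reagents that add atoms: hydrogen peroxide, OO; 9-borabicyclo[3.3.1]nonane, B1C2CCCC1CCC2 (held only in intermediate 8)
Why: Anti-Markovnikov hydroboration–oxidation of a 1,1-disubstituted alkene puts boron, then oxygen, on the exocyclic carbon; the borane should approach the face away from the C4 side chain, so the new C3–H lies trans to it and the cis alcohol predominates, an outcome that step 7 corrects.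

Step 7
Reactants: 9 [(3R,4R)-4-{(R)-[4-(benzyloxy)-3-methoxyphenyl][(tert-butyldimethylsilyl)oxy]methyl}oxolan-3-yl]methanol
Product: 11 (3R,4R)-4-{(R)-[4-(benzyloxy)-3-methoxyphenyl][(tert-butyldimethylsilyl)oxy]methyl}oxolane-3-carbaldehyde (3,4-trans), via cis-aldehyde 10 (not isolated)
Conditions: DMP, CH2Cl2, 0 °C → rt; aq. NaHCO3/Na2S2O3 wash; crude in CH2Cl2, DBU (0.3 equiv), rt
Reagents that add atoms: none
Why: Dess–Martin oxidation gives the configurationally labile cis aldehyde, and DBU equilibrates C3 through the enolate to the trans isomer, in which the formyl group and the bulky C4 side chain avoid each other; ring opening by β-elimination of O1 is the reverse of a 5-endo-trig closure and poorly aligned, and the silyloxy group is not β to the carbonyl.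

Step 8
Reactants: 11 (3R,4R)-4-{(R)-[4-(benzyloxy)-3-methoxyphenyl][(tert-butyldimethylsilyl)oxy]methyl}oxolane-3-carbaldehyde; 12 1-(benzyloxy)-4-bromo-2-methoxybenzene
Product: 14 [4-(benzyloxy)-3-methoxyphenyl][(3R,4R)-4-{(R)-[4-(benzyloxy)-3-methoxyphenyl][(tert-butyldimethylsilyl)oxy]methyl}oxolan-3-yl]methanol as both epimers at Ca, via arylmagnesium bromide 13 (not isolated)
Conditions: 12, Mg, I2 (cat.), THF, reflux → rt; then 11, THF, −78 → 0 °C
Reagents that add atoms: magnesium, [Mg] (held only in intermediate 13)
Why: Grignard addition to an aldehyde forms the Ca–aryl bond; addition at low temperature outruns enolisation, the trans ring relation is the stable one in any case, and the Ca mixture is accepted because step 9 removes this centre.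

Step 9
Reactants: 14 [4-(benzyloxy)-3-methoxyphenyl][(3R,4R)-4-{(R)-[4-(benzyloxy)-3-methoxyphenyl][(tert-butyldimethylsilyl)oxy]methyl}oxolan-3-yl]methanol (epimers at Ca)
Product: 15 [4-(benzyloxy)-3-methoxyphenyl][(3R,4R)-4-{(R)-[4-(benzyloxy)-3-methoxyphenyl][(tert-butyldimethylsilyl)oxy]methyl}oxolan-3-yl]methanone
Conditions: DMP, CH2Cl2, 0 °C → rt
Reagents that add atoms: none
Why: Dess–Martin oxidation of a secondary benzylic alcohol converts both Ca epimers into one aryl ketone; the α-centre C3 already has the thermodynamically preferred trans configuration.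

Step 10
Reactants: 15 [4-(benzyloxy)-3-methoxyphenyl][(3R,4R)-4-{(R)-[4-(benzyloxy)-3-methoxyphenyl][(tert-butyldimethylsilyl)oxy]methyl}oxolan-3-yl]methanone
Product: 16 (S)-[4-(benzyloxy)-3-methoxyphenyl][(3R,4R)-4-{(R)-[4-(benzyloxy)-3-methoxyphenyl][(tert-butyldimethylsilyl)oxy]methyl}oxolan-3-yl]methanol
Conditions: (R)-2-methyl-CBS-oxazaborolidine (0.5 equiv), BH3·SMe2, THF, −20 → 0 °C; then MeOH
Reagents that add atoms: none
Why: CBS reduction of an aryl alkyl ketone; with the aryl group as the large substituent the (R)-catalyst should deliver hydride to give the (S)-carbinol, as it does with acetophenone, and Felkin–Anh attack anti to the C4 branch predicts the same sense, so catalyst and substrate are expected to reinforce each other.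

Step 11
Reactants: 16 (S)-[4-(benzyloxy)-3-methoxyphenyl][(3R,4R)-4-{(R)-[4-(benzyloxy)-3-methoxyphenyl][(tert-butyldimethylsilyl)oxy]methyl}oxolan-3-yl]methanol
Product: 17 (S)-[4-(benzyloxy)-3-methoxyphenyl][(3R,4R)-4-{(R)-[4-(benzyloxy)-3-methoxyphenyl](hydroxy)methyl}oxolan-3-yl]methanol
Conditions: n-Bu4NF, THF, 0 °C → rt
Reagents that add atoms: none
Why: Fluoride-induced cleavage of the silyl ether; with the phenols still benzylated no phenoxide forms, so the benzylic carbinols cannot ionise through quinone methides.

Step 12
Reactants: 17 (S)-[4-(benzyloxy)-3-methoxyphenyl][(3R,4R)-4-{(R)-[4-(benzyloxy)-3-methoxyphenyl](hydroxy)methyl}oxolan-3-yl]methanol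
Product: 18 4-[(S)-hydroxy{(3R,4R)-4-[(R)-hydroxy(4-hydroxy-3-methoxyphenyl)methyl]oxolan-3-yl}methyl]-2-methoxyphenol
Conditions: H2 (1 atm), Pd/C (10 %), EtOAc/MeOH, rt, stopped at full conversion
Reagents that add atoms: none
Why: Hydrogenolysis of aryl benzyl ethers under neutral conditions is normally much faster than cleavage of secondary benzylic alcohols, and no stereocentre is touched.

## Compound list

1 | ferulic acid, (E)-3-(4-hydroxy-3-methoxyphenyl)prop-2-enoic acid | COc1cc(/C=C/C(=O)O)ccc1O | starting material
2 | benzyl (E)-3-[4-(benzyloxy)-3-methoxyphenyl]prop-2-enoate | COc1cc(/C=C/C(=O)OCc2ccccc2)ccc1OCc1ccccc1 | intermediate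
3 | (E)-3-[4-(benzyloxy)-3-methoxyphenyl]prop-2-en-1-ol | COc1cc(/C=C/CO)ccc1OCc1ccccc1 | intermediate
4 | propargyl bromide (3-bromoprop-1-yne) | C#CCBr | starting material
5 | 1-(benzyloxy)-2-methoxy-4-[(E)-3-(prop-2-yn-1-yloxy)prop-1-en-1-yl]benzene | C#CCOC/C=C/c1ccc(OCc2ccccc2)c(OC)c1 | intermediate
6 | (R)-[4-(benzyloxy)-3-methoxyphenyl][(3R)-4-methylideneoxolan-3-yl]methanol | C=C1COC[C@@H]1[C@@H](O)c1ccc(OCc2ccccc2)c(OC)c1 | intermediate
7 | tert-butyl{(R)-[4-(benzyloxy)-3-methoxyphenyl][(3R)-4-methylideneoxolan-3-yl]methoxy}dimethylsilane | C=C1COC[C@@H]1[C@@H](O[Si](C)(C)C(C)(C)C)c1ccc(OCc2ccccc2)c(OC)c1 | intermediate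
8 | 9-{[(3S,4R)-4-{(R)-[4-(benzyloxy)-3-methoxyphenyl][(tert-butyldimethylsilyl)oxy]methyl}oxolan-3-yl]methyl}-9-borabicyclo[3.3.1]nonane (3,4-cis) | C1CCC2CCCC1B2C[C@@H]1COC[C@@H]1[C@@H](O[Si](C)(C)C(C)(C)C)c1ccc(OCc2ccccc2)c(OC)c1 | intermediate (not isolated)
9 | [(3R,4R)-4-{(R)-[4-(benzyloxy)-3-methoxyphenyl][(tert-butyldimethylsilyl)oxy]methyl}oxolan-3-yl]methanol (3,4-cis) | OC[C@@H]1COC[C@@H]1[C@@H](O[Si](C)(C)C(C)(C)C)c1ccc(OCc2ccccc2)c(OC)c1 | intermediate
10 | (3S,4R)-4-{(R)-[4-(benzyloxy)-3-methoxyphenyl][(tert-butyldimethylsilyl)oxy]methyl}oxolane-3-carbaldehyde (3,4-cis) | O=C[C@@H]1COC[C@@H]1[C@@H](O[Si](C)(C)C(C)(C)C)c1ccc(OCc2ccccc2)c(OC)c1 | intermediate (not isolated)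
11 | (3R,4R)-4-{(R)-[4-(benzyloxy)-3-methoxyphenyl][(tert-butyldimethylsilyl)oxy]methyl}oxolane-3-carbaldehyde (3,4-trans) | O=C[C@H]1COC[C@@H]1[C@@H](O[Si](C)(C)C(C)(C)C)c1ccc(OCc2ccccc2)c(OC)c1 | intermediate
12 | 1-(benzyloxy)-4-bromo-2-methoxybenzene | COc1cc(Br)ccc1OCc1ccccc1 | starting material
13 | [4-(benzyloxy)-3-methoxyphenyl]magnesium bromide | COc1cc([Mg]Br)ccc1OCc1ccccc1 | intermediate (not isolated)
14 | [4-(benzyloxy)-3-methoxyphenyl][(3R,4R)-4-{(R)-[4-(benzyloxy)-3-methoxyphenyl][(tert-butyldimethylsilyl)oxy]methyl}oxolan-3-yl]methanol, both epimers at Ca | COc1cc(C(O)[C@H]2COC[C@@H]2[C@@H](O[Si](C)(C)C(C)(C)C)c2ccc(OCc3ccccc3)c(OC)c2)ccc1OCc1ccccc1 | intermediate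
15 | [4-(benzyloxy)-3-methoxyphenyl][(3R,4R)-4-{(R)-[4-(benzyloxy)-3-methoxyphenyl][(tert-butyldimethylsilyl)oxy]methyl}oxolan-3-yl]methanone | COc1cc(C(=O)[C@H]2COC[C@@H]2[C@@H](O[Si](C)(C)C(C)(C)C)c2ccc(OCc3ccccc3)c(OC)c2)ccc1OCc1ccccc1 | intermediate
16 | (S)-[4-(benzyloxy)-3-methoxyphenyl][(3R,4R)-4-{(R)-[4-(benzyloxy)-3-methoxyphenyl][(tert-butyldimethylsilyl)oxy]methyl}oxolan-3-yl]methanol | COc1cc([C@@H](O)[C@H]2COC[C@@H]2[C@@H](O[Si](C)(C)C(C)(C)C)c2ccc(OCc3ccccc3)c(OC)c2)ccc1OCc1ccccc1 | intermediate
17 | (S)-[4-(benzyloxy)-3-methoxyphenyl][(3R,4R)-4-{(R)-[4-(benzyloxy)-3-methoxyphenyl](hydroxy)methyl}oxolan-3-yl]methanol | COc1cc([C@@H](O)[C@H]2COC[C@@H]2[C@@H](O)c2ccc(OCc3ccccc3)c(OC)c2)ccc1OCc1ccccc1 | intermediate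
18 | 4-[(S)-hydroxy{(3R,4R)-4-[(R)-hydroxy(4-hydroxy-3-methoxyphenyl)methyl]oxolan-3-yl}methyl]-2-methoxyphenol | COc1cc([C@@H](O)[C@H]2COC[C@@H]2[C@@H](O)c2ccc(O)c(OC)c2)ccc1O | target

## Step count and risk assessment

Total: 12 steps. Longest linear sequence: 12 steps, from 1 to 18. Bromide 12 is purchased and converted to 13 within step 8.

**Step 4 (key step).**
- What may go wrong: insufficient enantioface discrimination. The chiral ligand on a linear two-coordinate gold centre sits far from the alkene, and a flexible oxygen tether with an unsubstituted alkyne terminus gives it little to hold.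
- Also possible: partial loss of anti stereospecificity if the p-alkoxy-stabilised cation lives long enough to rotate about C4–Cb before water arrives; acid-promoted ionisation of the product carbinol; hydration of the alkyne.
- Fallback, from 5 back to 6: the cyclisation is run with an achiral catalyst (PtCl2 in aqueous acetone, divalent platinum, or Ph3PAuCl/AgOTf in aqueous dioxane) purely for its anti stereospecificity. This gives racemic (R*,R*)-[4-(benzyloxy)-3-methoxyphenyl](4-methylideneoxolan-3-yl)methanol F1. Acylation with (1S)-camphanic chloride (Et3N, DMAP, CH2Cl2) gives the camphanate of the (R,R) alcohol F2 and the diastereomeric camphanate of the (S,S) alcohol F3. These are separated by crystallisation or chromatography, and methanolysis of F2 (K2CO3, MeOH) returns the route at 6.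

**Step 7 (oxidation and epimerisation).**
- What may go wrong: incomplete or unclean equilibration. The aldehyde may undergo self-aldol addition or base-induced opening of the ring before the trans isomer is fully reached, or the equilibrium may not lie far enough on the trans side.
- Fallback, from 9 back to 15: 9 is oxidised with DMP and the crude cis aldehyde 10 is added at once to Grignard reagent 13 without any base treatment. This gives the 3,4-cis carbinols F4 as a Ca mixture. DMP oxidation gives the 3,4-cis aryl ketone F5, which cannot self-condense. It is equilibrated with DBU in CH2Cl2 or K2CO3 in MeOH to the trans ketone, and the route is rejoined at 15.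

**Step 10 (CBS reduction).**
- What may go wrong: weak facial selectivity in hydride delivery. The ring-bound, α-branched alkyl group is a less clear small substituent than methyl, so catalyst control is weaker than for aryl methyl ketones, and uncatalysed borane reduction can erode it further.
- Fallback, from 15 back to 16: catalyst control is given up. Ketone 15 is reduced with the bulky achiral hydride LiBH(s-Bu)3 in THF at −78 °C, relying on Felkin–Anh attack anti to the C4 branch. The two Ca epimers are diastereomers and are separated by chromatography. The unwanted (R)-Ca epimer of 16, F6, is returned to 15 by DMP oxidation and recycled. The (S) epimer is 16.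

**Step 12 (hydrogenolysis).**
- What may go wrong: reductive loss of a benzylic hydroxyl group. Once a phenol is free, the p-hydroxybenzylic C–OH bond is activated towards hydrogenolysis, and slow debenzylation would invite forcing conditions.
- Fallback, from 16 back to 18: the order of deprotection is changed so that both carbinols are masked during hydrogenolysis. Silylation of 16 (TBSOTf, 2,6-lutidine) gives the bis(silyl ether) F7. Hydrogenolysis (H2, Pd/C, EtOAc) gives the bis(silyl ether) bisphenol F8. Desilylation with n-Bu4NF buffered with acetic acid in THF gives 18.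

## Further compounds

F1 | step 4 | racemic (R*,R*)-[4-(benzyloxy)-3-methoxyphenyl](4-methylideneoxolan-3-yl)methanol | C=C1COC[C@@H]1[C@@H](O)c1ccc(OCc2ccccc2)c(OC)c1.C=C1COC[C@H]1[C@H](O)c1ccc(OCc2ccccc2)c(OC)c1
F2 | step 4 | (R)-[4-(benzyloxy)-3-methoxyphenyl][(3R)-4-methylideneoxolan-3-yl]methyl (1S,4R)-4,7,7-trimethyl-3-oxo-2-oxabicyclo[2.2.1]heptane-1-carboxylate | C=C1COC[C@@H]1[C@@H](OC(=O)[C@@]23CC[C@@](C)(C(=O)O2)C3(C)C)c1ccc(OCc2ccccc2)c(OC)c1
F3 | step 4 | (S)-[4-(benzyloxy)-3-methoxyphenyl][(3S)-4-methylideneoxolan-3-yl]methyl (1S,4R)-4,7,7-trimethyl-3-oxo-2-oxabicyclo[2.2.1]heptane-1-carboxylate | C=C1COC[C@H]1[C@H](OC(=O)[C@@]23CC[C@@](C)(C(=O)O2)C3(C)C)c1ccc(OCc2ccccc2)c(OC)c1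
F4 | step 7 | [4-(benzyloxy)-3-methoxyphenyl][(3S,4R)-4-{(R)-[4-(benzyloxy)-3-methoxyphenyl][(tert-butyldimethylsilyl)oxy]methyl}oxolan-3-yl]methanol (3,4-cis), both epimers at Ca | COc1cc(C(O)[C@@H]2COC[C@@H]2[C@@H](O[Si](C)(C)C(C)(C)C)c2ccc(OCc3ccccc3)c(OC)c2)ccc1OCc1ccccc1
F5 | step 7 | [4-(benzyloxy)-3-methoxyphenyl][(3S,4R)-4-{(R)-[4-(benzyloxy)-3-methoxyphenyl][(tert-butyldimethylsilyl)oxy]methyl}oxolan-3-yl]methanone (3,4-cis) | COc1cc(C(=O)[C@@H]2COC[C@@H]2[C@@H](O[Si](C)(C)C(C)(C)C)c2ccc(OCc3ccccc3)c(OC)c2)ccc1OCc1ccccc1
F6 | step 10 | (R)-[4-(benzyloxy)-3-methoxyphenyl][(3R,4R)-4-{(R)-[4-(benzyloxy)-3-methoxyphenyl][(tert-butyldimethylsilyl)oxy]methyl}oxolan-3-yl]methanol | COc1cc([C@H](O)[C@H]2COC[C@@H]2[C@@H](O[Si](C)(C)C(C)(C)C)c2ccc(OCc3ccccc3)c(OC)c2)ccc1OCc1ccccc1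
F7 | step 12 | (3R,4R)-3-{(S)-[4-(benzyloxy)-3-methoxyphenyl][(tert-butyldimethylsilyl)oxy]methyl}-4-{(R)-[4-(benzyloxy)-3-methoxyphenyl][(tert-butyldimethylsilyl)oxy]methyl}oxolane | COc1cc([C@@H](O[Si](C)(C)C(C)(C)C)[C@H]2COC[C@@H]2[C@@H](O[Si](C)(C)C(C)(C)C)c2ccc(OCc3ccccc3)c(OC)c2)ccc1OCc1ccccc1
F8 | step 12 | (3R,4R)-3-{(S)-[(tert-butyldimethylsilyl)oxy](4-hydroxy-3-methoxyphenyl)methyl}-4-{(R)-[(tert-butyldimethylsilyl)oxy](4-hydroxy-3-methoxyphenyl)methyl}oxolane | COc1cc([C@@H](O[Si](C)(C)C(C)(C)C)[C@H]2COC[C@@H]2[C@@H](O[Si](C)(C)C(C)(C)C)c2ccc(O)c(OC)c2)ccc1O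
A1 | alternative 1 | dimethyl 2,3-bis[4-(benzyloxy)-3-methoxybenzoyl]butanedioate (stereolabile at both α-carbons) | COC(=O)C(C(=O)c1ccc(OCc2ccccc2)c(OC)c1)C(C(=O)OC)C(=O)c1ccc(OCc2ccccc2)c(OC)c1
A2 | alternative 1 | C2-symmetric cis-fused 2,6-bis[4-(benzyloxy)-3-methoxyphenyl]-3,7-dioxabicyclo[3.3.0]octane-4,8-dione, both aryl groups exo | COc1cc([C@@H]3[C@H]2C(=O)O[C@H](c4ccc(OCc5ccccc5)c(OC)c4)[C@H]2C(=O)O3)ccc1OCc1ccccc1
A3 | alternative 2 | (3Z,4Z)-3,4-bis{[4-(benzyloxy)-3-methoxyphenyl]methylidene}oxolane, aryl groups pointing outward | COc1cc(/C=C2\COC/C2=C\c2ccc(OCc3ccccc3)c(OC)c2)ccc1OCc1ccccc1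
A4 | alternative 2 | meso cis-3,6-bis[4-(benzyloxy)-3-methoxyphenyl]-3,6-dihydro-1,2-dioxine fused at C4–C5 to a 2,5-dihydrofuran | COc1cc([C@H]2OO[C@@H](c3ccc(OCc4ccccc4)c(OC)c3)C3=C2COC3)ccc1OCc1ccccc1
A5 | alternative 3 | 3-{(S)-[4-(benzyloxy)-3-methoxyphenyl][(tert-butyldimethylsilyl)oxy]methyl}cyclobutan-1-one | COc1cc([C@@H](O[Si](C)(C)C(C)(C)C)C2CC(=O)C2)ccc1OCc1ccccc1
A6 | alternative 3 | (4R)-4-{(S)-[4-(benzyloxy)-3-methoxyphenyl][(tert-butyldimethylsilyl)oxy]methyl}oxolan-2-one | COc1cc([C@@H](O[Si](C)(C)C(C)(C)C)[C@H]2COC(=O)C2)ccc1OCc1ccccc1
A7 | alternative 3 | 4-(benzyloxy)-3-methoxybenzaldehyde | COc1cc(C=O)ccc1OCc1ccccc1
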